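Numbering the side chain from the benzylic carbon (C1; acetoxy stereocentre C2; carbinol C13), everything rests on cutting C4–C5. This bond sits inside the unbranched, heteroatom-free methylene run C3–C12, where an alkene of either geometry is a traceless precursor. Ruthenium-catalysed cross-metathesis of (R)-homoallylic acetate 8 (C2 and its acetate already in place, phenol masked as benzyl ether) with unprotected dec-9-en-1-ol 9 therefore joins both halves in one catalytic operation, losing only ethylene; a single hydrogenation then saturates the E/Z mixture and frees the phenol. The C2 configuration is relayed from (S)-epichlorohydrin through two copper-catalysed Grignard openings.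

Key step: step 4

Remark: 10 is expected as an E/Z mixture and is drawn as its E isomer; both isomers give 11 in step 5.

Step 1
Reactants: 1 3-bromo-5-methoxyphenol
Product: 2 1-(benzyloxy)-3-bromo-5-methoxybenzene
Conditions: BnBr (1.1 equiv), K2CO3, acetone, reflux
Reagents that add atoms: benzyl bromide, BrCc1ccccc1
Why: Williamson etherification of the only acidic site masks the phenol against the Grignard chemistry with a group that the final hydrogenation removes at no extra cost.

Step 2
Reactants: 2 1-(benzyloxy)-3-bromo-5-methoxybenzene; 3 (S)-epichlorohydrin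
Product: 6 (S)-2-[3-(benzyloxy)-5-methoxybenzyl]oxirane, via arylmagnesium bromide 4 (not isolated), via chlorohydrin 5 (not isolated)
Conditions: Mg, THF, 40 °C; CuI (10 mol %), 3 (1.1 equiv), THF, −40 → 0 °C; H2O quench, extraction; crude 5, NaOH, THF/H2O, 0 °C → rt
Reagents that add atoms: none
Why: Copper-catalysed SN2 opening of the epoxide CH2 of epichlorohydrin by the aryl Grignard reagent, then base-mediated 3-exo-tet closure onto the CH2Cl carbon (intramolecular Williamson epoxide formation), never breaks the C–O bond at the stereocentre, so (S)-3 should be relayed to (S)-6 as long as low temperature and CuI keep direct chloride displacement negligible.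

Step 3
Reactants: 6 (S)-2-[3-(benzyloxy)-5-methoxybenzyl]oxirane
Product: 8 (R)-1-[3-(benzyloxy)-5-methoxyphenyl]pent-4-en-2-yl acetate, via bromomagnesium alkoxide 7 (not isolated)
Conditions: CH2=CHMgBr (1.5 equiv), CuI (10 mol %), THF, −30 → 0 °C; then Ac2O (4 equiv), DMAP (10 mol %), 0 °C → rt
Reagents that add atoms: vinylmagnesium bromide, C=C[Mg]Br; acetic anhydride, CC(=O)OC(C)=O
Why: Copper-catalysed Grignard opening of the terminal epoxide at its unsubstituted carbon (SN2; the stereocentre is untouched and only its descriptor changes from S to R through CIP priorities) is followed by O-acylation of the magnesium alkoxide in the same flask, which places the acetate before any primary hydroxyl exists in the molecule.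

Step 4
Reactants: 8 (R)-1-[3-(benzyloxy)-5-methoxyphenyl]pent-4-en-2-yl acetate; 9 dec-9-en-1-ol (3 equiv)
Product: 10 (2R,4E)-1-[3-(benzyloxy)-5-methoxyphenyl]-13-hydroxytridec-4-en-2-yl acetate (E/Z mixture expected)
Conditions: Grubbs II (5 mol %), 1,4-benzoquinone (10 mol %), CH2Cl2, 40 °C, Ar sweep
Reagents that add atoms: none
Why: Olefin cross-metathesis by the Chauvin mechanism: the Ru alkylidene undergoes [2+2] cycloaddition and cycloreversion with each terminal alkene through ruthenacyclobutanes, expelling ethylene and forming the C4=C5 bond. The closest known reaction type is the routine cross-metathesis of two unhindered (type I) terminal olefins with second-generation Ru–NHC catalysts, which tolerate free alcohols, esters and aryl ethers. No ring is closed and no stereocentre is made: C2 is homoallylic and untouched, and the geometry of the new alkene does not matter because both isomers give the same saturated chain in step 5. The selectivity needed is cross- over homo-coupling, which should be secured by a threefold excess of cheap 9 (its diol homodimer is much more polar than 10 and remains metathesis-active) and by sweeping out ethylene. 1,4-Benzoquinone is added to suppress Ru–H double-bond migration, which would otherwise change the chain length by one carbon or move the alkene next to the acetate.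

Step 5
Reactants: 10 (2R,4E)-1-[3-(benzyloxy)-5-methoxyphenyl]-13-hydroxytridec-4-en-2-yl acetate
Product: 11 (R)-13-hydroxy-1-(3-hydroxy-5-methoxyphenyl)tridecan-2-yl acetate
Conditions: H2 (1 atm), 10 % Pd/C, EtOAc, rt
Reagents that add atoms: none
Why: Heterogeneous catalytic hydrogenation should saturate the disubstituted alkene (both geometries converge) and hydrogenolyse the aryl benzyl ether in one operation, while the secondary acetate, which is neither benzylic nor allylic, survives in the neutral aprotic medium.

Compound list
1 | 3-bromo-5-methoxyphenol | COc1cc(O)cc(Br)c1 | starting material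
2 | 1-(benzyloxy)-3-bromo-5-methoxybenzene | COc1cc(Br)cc(OCc2ccccc2)c1 | intermediate
3 | (S)-epichlorohydrin, (S)-2-(chloromethyl)oxirane | ClC[C@@H]1CO1 | starting material
4 | [3-(benzyloxy)-5-methoxyphenyl]magnesium bromide | COc1cc([Mg]Br)cc(OCc2ccccc2)c1 | intermediate
5 | (S)-1-[3-(benzyloxy)-5-methoxyphenyl]-3-chloropropan-2-ol | COc1cc(OCc2ccccc2)cc(C[C@@H](CCl)O)c1 | intermediate
6 | (S)-2-[3-(benzyloxy)-5-methoxybenzyl]oxirane | COc1cc(OCc2ccccc2)cc(C[C@H]3CO3)c1 | intermediate
7 | bromomagnesium (R)-1-[3-(benzyloxy)-5-methoxyphenyl]pent-4-en-2-olate | COc1cc(OCc2ccccc2)cc(C[C@@H](CC=C)O[Mg]Br)c1 | intermediate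
8 | (R)-1-[3-(benzyloxy)-5-methoxyphenyl]pent-4-en-2-yl acetate | COc1cc(OCc2ccccc2)cc(C[C@@H](CC=C)OC(C)=O)c1 | intermediate
9 | dec-9-en-1-ol | C=CCCCCCCCCO | starting material
10 | (2R,4E)-1-[3-(benzyloxy)-5-methoxyphenyl]-13-hydroxytridec-4-en-2-yl acetate (E drawn, Z also expected) | COc1cc(OCc2ccccc2)cc(C[C@@H](C/C=C/CCCCCCCCO)OC(C)=O)c1 | intermediate
11 | (R)-13-hydroxy-1-(3-hydroxy-5-methoxyphenyl)tridecan-2-yl acetate | COc1cc(O)cc(C[C@@H](CCCCCCCCCCCO)OC(C)=O)c1 | target

Total step count: 5
Longest linear sequence: 5 steps (1 → 2 → 6 → 8 → 10 → 11)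

Steps most likely to fail

1. Step 4 (key step). What may go wrong: statistical metathesis, with homodimerisation of each terminal olefin competing with the cross-coupling, and ruthenium-hydride double-bond migration that scrambles the chain length. Fallback: the same C4–C5 bond is made at the alkane oxidation level by opening a temporary oxetane ring that ties the C2 oxygen to C4. Setting out from 6, ring expansion with dimethylsulfoxonium methylide (Me3S(O)I, KOtBu, t-BuOH, 70 °C) should give (S)-2-[3-(benzyloxy)-5-methoxybenzyl]oxetane F1. Benzyl 9-bromononyl ether F2 (from 9-bromononan-1-ol, benzyl 2,2,2-trichloroacetimidate, cat. TfOH) is converted with Mg in THF into [9-(benzyloxy)nonyl]magnesium bromide F3. With CuI (10 mol %) in refluxing THF, F3 should open F1 at its unsubstituted CH2 to give (R)-13-(benzyloxy)-1-[3-(benzyloxy)-5-methoxyphenyl]tridecan-2-ol F4. Acetylation (Ac2O, pyridine, DMAP) should give (R)-13-(benzyloxy)-1-[3-(benzyloxy)-5-methoxyphenyl]tridecan-2-yl acetate F5. Hydrogenolysis of both benzyl ethers (H2, Pd/C, EtOAc) comes back to the route at 11.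

2. Step 3. What may go wrong: opening of the epoxide by magnesium halide to a halohydrin instead of vinyl transfer, and incomplete acylation of the aggregated magnesium alkoxide while excess Grignard reagent consumes the anhydride. Fallback: the two-carbon unit is brought in as an alkyne without Grignard or copper reagents. Setting out from 6, lithium acetylide–ethylenediamine complex in DMSO at rt should open the epoxide at its terminus to give (R)-1-[3-(benzyloxy)-5-methoxyphenyl]pent-4-yn-2-ol F6. Acetylation of the isolated alcohol (Ac2O, pyridine, DMAP) should give (R)-1-[3-(benzyloxy)-5-methoxyphenyl]pent-4-yn-2-yl acetate F7. Lindlar semihydrogenation (H2, Pd/CaCO3/Pb, quinoline, EtOAc), which leaves the benzyl ether intact, comes back to the route at 8.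

3. Step 2. What may go wrong: erosion of enantiopurity through halide-mediated epoxide–halohydrin interconversion of epichlorohydrin or direct displacement of chloride (both lead to the antipode), and biaryl homocoupling during Grignard formation. Fallback: the stereocentre is set by resolution instead of chiral-pool relay. Setting out from 2, the Grignard reagent 4 is allylated with allyl bromide (THF, 0 °C) to give 1-allyl-3-(benzyloxy)-5-methoxybenzene F8. Epoxidation (mCPBA, NaHCO3, CH2Cl2, 0 °C) should give rac-2-[3-(benzyloxy)-5-methoxybenzyl]oxirane F9. Hydrolytic kinetic resolution with (S,S)-(salen)Co(III)OAc (0.5 mol %) and H2O (0.55 equiv) is expected, by analogy with simple 2-alkyloxiranes, to hydrolyse the R enantiomer to (R)-3-[3-(benzyloxy)-5-methoxyphenyl]propane-1,2-diol F10 and leave the S epoxide, which comes back to the route at 6.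

Further compounds
F1 | step 4 | (S)-2-[3-(benzyloxy)-5-methoxybenzyl]oxetane | COc1cc(OCc2ccccc2)cc(C[C@H]3CCO3)c1
F2 | step 4 | benzyl 9-bromononyl ether | BrCCCCCCCCCOCc1ccccc1
F3 | step 4 | [9-(benzyloxy)nonyl]magnesium bromide | Br[Mg]CCCCCCCCCOCc1ccccc1
F4 | step 4 | (R)-13-(benzyloxy)-1-[3-(benzyloxy)-5-methoxyphenyl]tridecan-2-ol | COc1cc(OCc2ccccc2)cc(C[C@@H](CCCCCCCCCCCOCc2ccccc2)O)c1
F5 | step 4 | (R)-13-(benzyloxy)-1-[3-(benzyloxy)-5-methoxyphenyl]tridecan-2-yl acetate | COc1cc(OCc2ccccc2)cc(C[C@@H](CCCCCCCCCCCOCc2ccccc2)OC(C)=O)c1
F6 | step 3 | (R)-1-[3-(benzyloxy)-5-methoxyphenyl]pent-4-yn-2-ol | COc1cc(OCc2ccccc2)cc(C[C@@H](CC#C)O)c1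
F7 | step 3 | (R)-1-[3-(benzyloxy)-5-methoxyphenyl]pent-4-yn-2-yl acetate | COc1cc(OCc2ccccc2)cc(C[C@@H](CC#C)OC(C)=O)c1
F8 | step 2 | 1-allyl-3-(benzyloxy)-5-methoxybenzene | C=CCc1cc(OC)cc(OCc2ccccc2)c1
F9 | step 2 | rac-2-[3-(benzyloxy)-5-methoxybenzyl]oxirane | COc1cc(OCc2ccccc2)cc(CC3CO3)c1
F10 | step 2 | (R)-3-[3-(benzyloxy)-5-methoxyphenyl]propane-1,2-diol | COc1cc(OCc2ccccc2)cc(C[C@@H](O)CO)c1
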